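Readings and results stem from a simulated flask on assumed constants; the scatter is artificial.

- A target curve that has gone flat is easily taken for a dead flask, but a flat line can also be a balance between target and what it has become, which is thermodynamic rather than kinetic control. The choice of remedy turns on that difference.

| flask | substrate | partner | temperature | remark | time |
|---|---|---|---|---|---|
| spring | 0.50 M | 0.525 M | 25 °C | the very flask that is asked about, followed so far |  |
| noon | 0.50 M | 0.525 M | 20 °C | run made earlier |  |
| flask | 0.50 M | 0.525 M | 25 °C |  | 3.0 h |

| run | time / min | target / % | substrate / % |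
|---|---|---|---|
| spring | 30.0 | 25.0 | 19.3 |
| spring | 60.0 | 14.2 | 3.6 |
| spring | 80.0 | 11.9 | 1.1 |
| spring | 120 | 9.9 | 0.2 |
| spring | 150 | 9.8 | 0.3 |
| noon | 30.0 | 29.6 | 39.8 |
| noon | 60.0 | 22.7 | 15.6 |
| noon | 80.0 | 17.9 | 8.6 |
| noon | 120 | 11.2 | 1.8 |
| noon | 150 | 8.6 | 0.7 |

(scatter of a reading: 0.3 percentage points)

1. target, in percent of the substrate first charged, at 3.0 h
2. the remedy with the largest gain of target, or "none" below 2 percentage points (Friday's / Wednesday's / Saturday's / Tuesday's / none)
3. target present, with what was taken out counted in, in percent of the substrate first charged, after Friday's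
4. target present, with what was taken out counted in, in percent of the substrate first charged, after Wednesday's

- Friday's: at 3.0 h raise the temperature by 20 K, then wait 3.0 h
- Wednesday's: at 3.0 h add partner, 50.0 % of the amount charged, then wait 3.0 h
- Saturday's: change nothing and wait 3.0 h more
- Tuesday's: at 3.0 h take out 90 % of the target then present, then wait 3.0 h

- what is taken out of target is counted as made
- additions bring no volume worth counting

- The flask asked about is the spring run itself. Its target reads 9.9 % at 120 min and 9.8 % at 150 min, with a scatter of 0.3 percentage points, so my number for 3.0 h is 9.8 %.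
- Both runs were charged with c(partner) 0.525 M and c(substrate) 0.50 M, yet the noon run, the colder one, is already at 8.6 % at 150 min and still falling. The level therefore moves with temperature.
- The quantity to carry is the rest ratio: the charge that is neither target nor substrate, divided by target, at the plateau. The last spring reading gives 9.17, and the last noon reading gives 10.5, which is still rising.
- Friday's rise of 20 K is 4 steps of the noon-to-spring gap. Repeating that step lowers the ratio, by my estimate, to 5.25, which puts target near 16.0 %. That is a low estimate, since noon target fell from 11.2 % at 120 min to 8.6 % at 150 min. One more drop of that size takes noon target to 6.00 %, and the same reckoning then puts Friday's target near 47.4 %.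
- For Tuesday's, I let the ratio re-form in what stays in the flask, and on that reckoning the total comes to 17.8 %.
- The last spring reading of substrate is 0.3 %, with a scatter of 0.3 points, so for Wednesday's added partner I keep 9.8 %. My choice is Friday's: Tuesday's 17.8 % lies inside Friday's span from 16.0 % to 47.4 %, and the noon target was still falling at its last reading.
- The forecast also gives 9.8 % at 3.0 h, but it calls the flask “simply dead at 3 h” and gives none as the remedy, 9.8 % for Friday's and 1.5 % for Wednesday's.

The flask gives 9.76 % at 3.0 h, and Friday's ends at 34.7 %, against 9.74 % after Wednesday's.

    partner + intermediate → target (k = 1.81 L mol⁻¹ min⁻¹, Ea = 50.0 kJ mol⁻¹)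
    substrate → intermediate (k = 0.0552 min⁻¹, Ea = 86.0 kJ mol⁻¹)
    target ⇌ isomer of the product (K = 8.63, k = 0.0781 min⁻¹, Ea = 92.0 kJ mol⁻¹, ΔH = −64.0 kJ mol⁻¹)
    2 intermediate → homo product (k = 0.750 L mol⁻¹ min⁻¹, Ea = 46.0 kJ mol⁻¹)
    (constants at 25 °C)

The ratio 9.17 on 9.76 % gives a rest of 89.5 %, and at 180 min the flask holds 84.1 % of isomer of the product and 6.17 % of homo product. The neighbour charged with 0.13 M of partner ends with 2.70 % of target, on which the ratio gives 24.8 %, and that neighbour holds 23.3 % of isomer of the product beside 72.8 % of homo product.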